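(The data come from a simulation from invented constants, and the scatter is random.)

Every first end group is either free or in a link, and every link has set free one by-product, so [first end groups] + [links] stays at its charge and [by-product] equals [links]. If the reversible step is fast, we can freeze one number, its equilibrium constant: [links] squared over [first end groups] times [second end groups].

| flask | first end groups | second end groups | remark | time |
|---|---|---|---|---|
| north | 5 mM | 2.4 mM (in portions, 3) | run made earlier; portions every 10 s |  |
| south-east | 5 mM | 3.6 mM (in portions, 3) | run made earlier; portions every 10 s |  |
| flask | 5.0 mM | 4.75 mM (in portions, 3) | the portions of second end groups follow each other after 10 s, the first at the start | 10 min |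

| run | time / min | links / % | first end groups / % |
|---|---|---|---|
| north | 0.833 | 41 | 54 |
| north | 1.33 | 47 | 56 |
| north | 2.00 | 44 | 61 |
| north | 3.00 | 44 | 59 |
| north | 4.00 | 41 | 56 |
| north | 6.00 | 44 | 59 |
| north | 10.0 | 43 | 59 |
| south-east | 1.33 | 63 | 41 |
| south-east | 3.00 | 59 | 44 |
| south-east | 4.00 | 59 | 44 |
| south-east | 6.00 | 53 | 48 |
| south-east | 8.00 | 54 | 48 |
| south-east | 10.0 | 55 | 50 |

(scatter of a reading: 2 percentage points)

- amount of links in the flask at 10 min, in percent of the first end groups charged
- amount of first end groups in the flask at 10 min, in percent of the first end groups charged
- concentration of second end groups at 10 min, in mM

- what is said of links includes crystals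
- crystals is a solid; its amount is given per volume of the solution
- on the list of suspects stand: first end groups + second end groups <-> links + by-product; 2 second end groups -> self-condensation product; crystals <-> links

The north run at 10.0 min reads 2.15 mM of links and 2.95 mM of first end groups. Taking the remainder of the charge, 0.250 mM, as free second end groups, we get a quotient of 6.27. This is a rough reading, since that remainder carries the scatter of 2 percentage points.

Our flask resembles the south-east run, with the same first end groups but 4.75 mM of second end groups against 3.6 mM. With the quotient frozen, we reckon 2.93 mM of links and 0.665 mM of free second end groups for south-east, and 3.48 mM and 1.27 mM for the flask.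

Yet the south-east readings of links drift from 63% to 55%. At 10.0 min the quotient asks for 0.483 mM free, so we read about 0.367 mM of the south-east charge as gone, which we assign to self-condensation. We take that loss to go with the square of [second end groups], and our reckoned free amount is larger in the flask than in south-east, so we scale it to 1.34 mM. Of the flask's extra 1.15 mM of charge, the extra loss by this estimate takes 0.973 mM, so we expect the flask and the south-east run to end close together. Solving again on the reduced charge of 3.41 mM, we expect 2.82 mM of links, or 56.5%.

The forecast gives 60% of links (52% to 69%), 41% of first end groups (32% to 49%) and 0.62 mM of second end groups (0.35 mM to 1 mM), with a loss “which pulls the reversible link-forming step backward”. Its links stand above ours.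

At 10 min the flask holds 57.3% of links, 42.7% of first end groups and 0.515 mM of second end groups.

    first end groups + second end groups ⇌ links + by-product (K = 7.40, k = 77.0 M⁻¹ s⁻¹)
    2 second end groups → self-condensation product (k = 2.20 M⁻¹ s⁻¹)
    crystals ⇌ links, rate k3*(cs3 - [links]) while solid is left; crystals form when [links] > cs3 (solubility = 2.90 mM, k = 1.60 s⁻¹)

At 10.0 min the forward link step in the flask uses second end groups 72 times as fast as self-condensation. Up to that time its backward turnover in the flask comes to 95% of the forward one. Our quotient, applied to the flask's links and first end groups, gives 0.614 mM of second end groups against the 0.515 mM found. For a neighbour flask charged with 2.8 mM of second end groups, the quotient on that whole charge gives 48.6% of links; the computed result for that neighbour is 46.0%.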